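Core numbering used throughout: C1 is the ketal carbon, then O2, C3, C4, C5, C6, C7, O8; the side chain on C1 is C1'–C6'.

## The problem

The target 32 is a 2,8-dioxabicyclo[3.2.1]octane. A tetrahydrofuran (O8, C1, C7, C6, C5) and a 1,3-dioxane (C1, O2, C3, C4, C5, O8) share C1, O8 and C5, and C1 carries an arm with an (E)-trisubstituted alkene and a remote (S)-methine at C5'. Three adjacent ring carbons each bear a carboxyl group: C3 is a CH, C4 a tertiary alcohol and C5 a fully substituted ether carbon. Two contiguous tetrasubstituted stereocentres flanked by a third therefore have to be made in a crowded, highly oxidised strip. C1 is not an independent problem, because the bridge can close in only one sense once C3 and C5 are fixed. C4 and C5 can be tied to each other through the geometry of a C4=C5 alkene, whereas C3 and C5' are isolated and need reagent control or the chiral pool. The side-chain alkene forbids ozonolysis, hydrogenation and undirected electrophilic epoxidation once the arm is present, and the ketal limits strong aqueous acid. At the carboxyl oxidation level the C3 hydrogen is epimerisable and the C3/C4 array is a beta-hydroxy carbonyl system open to retro-aldol cleavage. The enabling feature is the anti relationship between the C5–O8 bond and the C4 hydroxyl. That is what invertive opening of a C4–C5 epoxide at C5 leaves behind; the C1 carbonyl oxygen sits three carbons from C5, and the C3 hydroxyl can close the dioxane onto C1.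

## Retrosynthesis

32 back to 29 (through 31 and 30). No skeletal bond is cut; the three carboxyl groups are traded for silyloxymethyl groups. Carrying esters instead is closed, because the alkene that sets C4 and C5 must be electron-rich and carry allylic hydroxyl handles. Compound 29 has no epimerisable or retro-aldol-prone centre. The forward price is a threefold oxidation of 30 through 31 that must avoid lactol formation and spare the side-chain alkene.

29 back to 27 (key disconnection). The C5–O8 and C1–O2 bonds are cut. Cutting both ketal bonds at C1 instead would return a keto triol whose two adjacent tertiary carbinols would have to be built one at a time. Cutting C5–O8 makes the C5 configuration the stereospecific result of invertive epoxide opening, and the oxirane oxygen becomes the C4 hydroxyl. Both rings and the C1 stereocentre vanish; 27 is acyclic with three stereocentres, two of them in one oxirane. The forward reaction must attack C5 and not C4, and oxocarbenium ion 28 must be closed by the C3 hydroxyl and not by the C4 oxygen.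

27 back to 24 (through 26 and 25). The two C–O bonds of the oxirane are cut; the ketone is masked as a dioxolane and the two new hydroxymethyl groups are left free as handles. The trans geometry of the tetrasubstituted alkene becomes the relative configuration of C4 and C5, and the tartrate sets the absolute sense. A dihydroxylation route would not give the anti C4–O/C5–O8 relationship without a further inversion. Two tetrasubstituted stereocentres are replaced by one alkene geometry. The forward steps need face selectivity next to the C3 stereocentre, chemoselectivity over the side-chain alkene, and ketal removal that leaves the oxirane closed.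

24 back to 20 (through 23 and 22). The C4–CH2O and C5–CH2O carbon–carbon bonds are cut. Anti addition across the C4≡C5 alkyne, steered by the C3 alkoxide, gives the required geometry with C3 and C6 trans. Syn carbometalation or ketone olefination would not, and lactone 22 both proves and locks the geometry. The tetrasubstituted alkene is reduced to an internal alkyne with one stereocentre. The forward steps are a regio- and anti-selective carbomagnesiation with a hydroxymethyl anion equivalent, carboxylation, silicon-to-oxygen exchange and lactone reduction.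

20 back to 16 and 17 (through 19). The C3–C4 bond is cut. This joins two fragments at the alkyne and leaves C3 as a ketone whose reduction is reagent-controlled. Direct asymmetric alkynylation at the aldehyde oxidation level would save a step but is less dependable for an unbranched, enolisable alpha-oxygenated aldehyde. The only core stereocentre is removed and 17 is a purchasable two-carbon piece. High enantioselectivity in the ynone reduction is required.

16 back to 11 and 12 (through 15 and 14). The C1–C7 bond is cut. This places C1 at a Weinreb amide, the carbon that the Claisen step delivers as an ester. Cutting C6–C7 or C5–C6 would need alkylations with homopropargylic halides that tend to eliminate. Compound 12 is a purchasable four-carbon unit. The ketone must be masked as dioxolane 15 to survive the acetylide, Grignard and hydride steps.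

11 back to 7 and 8 (through 10). The C1'–C2' bond is cut and the alkene moves. The (E)-trisubstituted alkene then arises from a chair transition state; a Wittig-type olefination of this pattern would give E/Z mixtures. Compound 7 is a simple allylic alcohol whose carbinol configuration is irrelevant. The rearrangement must be E-selective and must not touch C5'.

7 back to 5 and 6, and 5 back to 1 and 2 (through 4). The carbinol–isopropenyl bond and the C6'–phenyl bond are cut. The C5' stereocentre is bought with 1, and an sp3–sp2 Negishi coupling avoids an auxiliary-based alkylation. All pieces are commercial. The alpha-chiral aldehyde 5 must not racemise.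

## Roads not taken

Alternative 1: The cut is C6–C7. The second-generation Grubbs catalyst would join the two vinyl groups of the divinyl 1,3-dioxane ketal A1 and close the five-membered ring to bicyclic alkene A2.
- Merits: the carboxyl groups are already esters, so no late triple oxidation is needed, and five-membered ring-closing metathesis is dependable.
- Weak points: A1 needs both vinyl groups axial on one face of the dioxane. At C5 this competes with the ester, and at C1 it must be set during a reversible ketalisation that involves a tertiary hydroxyl. Both reacting alkenes sit on fully substituted carbons and A2 is strained. C6=C7 must then be saturated without touching the side-chain alkene. The key step sets none of C3, C4 or C5.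
- Comparison: this road is better in oxidation-state economy and has a shorter end game. The chosen plan sets against it that C4, C5 and C1 all follow from one alkene geometry, one reagent-controlled epoxidation and a stereospecific cascade on acyclic 27.

Alternative 2: The cut is C3–C4. The lithium enolate of the glycolate unit in mixed ketal A3 would add to the non-enolisable C4 keto ester and close the dioxane, giving trimethyl ester A4.
- Merits: A4 is one hydrolysis from 32, the carboxyls need no adjustment, and only one enolate can form.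
- Weak points: C3 and C4 are created together with no control element beyond the forming ring, and the aldol is reversible. A3 needs its glycolate oxygen at C1 cis to the keto ester arm, an anomeric relationship that is labile. The 1,2-dicarbonyl unit invites hydration and attack at the ester carbonyl.
- Comparison: if the aldol gave the right diastereomer, this road would be clearly shorter after its key step (one step against three). The chosen plan trades those steps for stereospecificity, since every stereocentre of 29 is fixed before or by the cascade.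

Alternative 3: The cuts are C5–O8, C5–C6 and C1–C7. Rh2(OAc)4 would convert diazo ester A5 into a carbenoid that the C1 ester carbonyl oxygen captures. The six-membered carbonyl ylide would add (E)-1,2-bis(phenylsulfonyl)ethene A6 to give cycloadduct A7.
- Merits: three bonds and both rings form in one step, the carboxyls are fully oxidised, C3 and C4 can come from the chiral pool, and this cycloaddition type is known for the ring system.
- Weak points: for a target with methylene groups at C6 and C7 the two sulfonyl groups of A7 are only placeholders. Their reductive removal next to the ketal carbon would more likely give a C6=C7 alkene, which must then be saturated selectively, and beta-alkoxy sulfone fragmentation threatens the ketal. The facial approach of A6 relative to the C4 substituents is not secured.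
- Comparison: this road equals or beats the chosen one in convergence and oxidation level. The chosen plan sets against it that C6 and C7 arrive as methylenes and nothing has to be removed after the ring-forming step.

Key step: step 17

Assumption: the facial senses of steps 10 and 14 are assigned from the usual empirical models (alkynyl group as the recognised substituent in the transfer hydrogenation; the tartrate face rule as established for simple E-configured primary allylic alcohols), and the ligand enantiomers named follow from these.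

Step 1
Reactants: 1 methyl (2R)-3-bromo-2-methylpropanoate; 2 iodobenzene
Product: 4 methyl (2S)-2-methyl-3-phenylpropanoate, via alkylzinc bromide 3 (not isolated)
Conditions: Zn dust, I2 (cat.), DMA, 70 °C; then 2, Pd2(dba)3 (cat.), P(o-tol)3, 40 °C
Reagents that add atoms: none
Why: Zinc insertion into the primary C–Br bond and Negishi sp3–sp2 coupling; the stereocentre is one carbon away from the metal and is untouched, the R-to-S change being only a change of substituent priority.

Step 2
Reactants: 4 methyl (2S)-2-methyl-3-phenylpropanoate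
Product: 5 (2S)-2-methyl-3-phenylpropanal
Conditions: i-Bu2AlH (1.05 equiv), CH2Cl2, −78 °C; MeOH, then aq. potassium sodium tartrate
Reagents that add atoms: none
Why: Partial hydride reduction of a methyl ester through the aluminium hemiacetal, which is stable at low temperature; the crude aldehyde is used at once to protect the alpha-stereocentre.

Step 3
Reactants: 5 (2S)-2-methyl-3-phenylpropanal; 6 (prop-1-en-2-yl)magnesium bromide
Product: 7 (3RS,4S)-2,4-dimethyl-5-phenylpent-1-en-3-ol (both C3 epimers)
Conditions: THF, −78 → 0 °C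
Reagents that add atoms: none
Why: Grignard 1,2-addition to the aldehyde; the new carbinol centre forms as a mixture, which does not matter because step 4 destroys it.

Step 4
Reactants: 7 (3RS,4S)-2,4-dimethyl-5-phenylpent-1-en-3-ol; 8 triethyl orthoacetate
Product: 10 ethyl (4E,6S)-4,6-dimethyl-7-phenylhept-4-enoate, via ketene acetal 9 (not isolated)
Conditions: EtCO2H (cat.), neat 8, 140 °C, EtOH distilled off
Reagents that add atoms: none
Why: Johnson–Claisen rearrangement; a chair transition state with the CH(CH3)CH2Ph group pseudo-equatorial should give the (E)-alkene from both epimers of 7, and C5' is a spectator.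

Step 5
Reactants: 10 ethyl (4E,6S)-4,6-dimethyl-7-phenylhept-4-enoate
Product: 11 (4E,6S)-N-methoxy-N,4,6-trimethyl-7-phenylhept-4-enamide
Conditions: MeNHOMe·HCl, i-PrMgCl, THF, −20 → 0 °C
Reagents that add atoms: N,O-dimethylhydroxylamine hydrochloride, CNOC.Cl
Why: Direct aminolysis of the ester by the chloromagnesium amide (Weinreb amide synthesis).

Step 6
Reactants: 11 (4E,6S)-N-methoxy-N,4,6-trimethyl-7-phenylhept-4-enamide; 12 (4-bromobut-1-yn-1-yl)trimethylsilane
Product: 14 (8E,10S)-8,10-dimethyl-11-phenyl-1-(trimethylsilyl)undec-8-en-1-yn-5-one, via Grignard reagent 13 (not isolated)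
Conditions: 12, Mg, THF, rt → 40 °C; then 11, 0 °C → rt
Reagents that add atoms: none
Why: Weinreb ketone synthesis; the chelated tetrahedral adduct stops at the ketone, and the silyl cap keeps the acidic alkyne hydrogen out of the Grignard formation.

Step 7
Reactants: 14 (8E,10S)-8,10-dimethyl-11-phenyl-1-(trimethylsilyl)undec-8-en-1-yn-5-one
Product: 15 trimethyl(4-{2-[(3E,5S)-3,5-dimethyl-6-phenylhex-3-en-1-yl]-1,3-dioxolan-2-yl}but-1-yn-1-yl)silane
Conditions: HO(CH2)2OH, PPTS (cat.), benzene, reflux (Dean–Stark)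
Reagents that add atoms: ethane-1,2-diol, OCCO
Why: Acid-catalysed ketalisation with azeotropic removal of water; the dioxolane masks the enolisable ketone for the organometallic and hydride steps 9 to 13.

Step 8
Reactants: 15 trimethyl(4-{2-[(3E,5S)-3,5-dimethyl-6-phenylhex-3-en-1-yl]-1,3-dioxolan-2-yl}but-1-yn-1-yl)silane
Product: 16 2-(but-3-yn-1-yl)-2-[(3E,5S)-3,5-dimethyl-6-phenylhex-3-en-1-yl]-1,3-dioxolane
Conditions: K2CO3, MeOH, rt
Reagents that add atoms: none
Why: Base-catalysed methanolysis of the alkynyl–silicon bond; ketal and alkene are inert.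

Step 9
Reactants: 16 2-(but-3-yn-1-yl)-2-[(3E,5S)-3,5-dimethyl-6-phenylhex-3-en-1-yl]-1,3-dioxolane; 17 2-[(tert-butyldimethylsilyl)oxy]-N-methoxy-N-methylacetamide
Product: 19 1-[(tert-butyldimethylsilyl)oxy]-6-{2-[(3E,5S)-3,5-dimethyl-6-phenylhex-3-en-1-yl]-1,3-dioxolan-2-yl}hex-3-yn-2-one, via lithium acetylide 18 (not isolated)
Conditions: n-BuLi, THF, −78 °C; then 17, −78 → 0 °C
Reagents that add atoms: none
Why: Acylation of a lithium acetylide by a Weinreb amide, which gives the ynone without over-addition.

Step 10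
Reactants: 19 1-[(tert-butyldimethylsilyl)oxy]-6-{2-[(3E,5S)-3,5-dimethyl-6-phenylhex-3-en-1-yl]-1,3-dioxolan-2-yl}hex-3-yn-2-one
Product: 20 (2S)-1-[(tert-butyldimethylsilyl)oxy]-6-{2-[(3E,5S)-3,5-dimethyl-6-phenylhex-3-en-1-yl]-1,3-dioxolan-2-yl}hex-3-yn-2-ol
Conditions: Ru[(R,R)-TsDPEN](p-cymene) (1 mol %), i-PrOH, rt
Reagents that add atoms: none
Why: Noyori asymmetric transfer hydrogenation of an alkynyl ketone (TsDPEN is the N-tosyl-1,2-diphenylethane-1,2-diamine ligand); with the alkynyl group recognised by the arene ligand, the (R,R)-catalyst should give the C3 carbinol shown, which is S because CH2OSi outranks the alkynyl carbon.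

Step 11
Reactants: 20 (2S)-1-[(tert-butyldimethylsilyl)oxy]-6-{2-[(3E,5S)-3,5-dimethyl-6-phenylhex-3-en-1-yl]-1,3-dioxolan-2-yl}hex-3-yn-2-ol
Product: 22 (5S)-5-{[(tert-butyldimethylsilyl)oxy]methyl}-3-(2-{2-[(3E,5S)-3,5-dimethyl-6-phenylhex-3-en-1-yl]-1,3-dioxolan-2-yl}ethyl)-4-{[dimethyl(propan-2-yloxy)silyl]methyl}furan-2(5H)-one, via cyclic vinylmagnesium alkoxide 21 (not isolated)
Conditions: (i-PrO)Me2SiCH2MgCl (4 equiv), CuI (10 mol %), THF, 0 → 40 °C; CO2 (gas), −20 °C → rt; aq. citric acid
Reagents that add atoms: (isopropoxydimethylsilyl)methylmagnesium chloride, CC(C)O[Si](C)(C)C[Mg]Cl; carbon dioxide, O=C=O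
Why: Chelation-controlled anti-carbomagnesiation of a propargylic alcohol: the C3 magnesium alkoxide directs the carbon group to the proximal alkyne carbon C4 and magnesium to C5 on the side of C3 (five-membered chelate 21). Carboxylation of the vinyl–magnesium bond with retention, then lactonisation on acidification, locks C3 and the C5 carboxyl cis, hence C3 and C6 trans.

Step 12
Reactants: 22 (5S)-5-{[(tert-butyldimethylsilyl)oxy]methyl}-3-(2-{2-[(3E,5S)-3,5-dimethyl-6-phenylhex-3-en-1-yl]-1,3-dioxolan-2-yl}ethyl)-4-{[dimethyl(propan-2-yloxy)silyl]methyl}furan-2(5H)-one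
Product: 23 (5S)-5-{[(tert-butyldimethylsilyl)oxy]methyl}-3-(2-{2-[(3E,5S)-3,5-dimethyl-6-phenylhex-3-en-1-yl]-1,3-dioxolan-2-yl}ethyl)-4-(hydroxymethyl)furan-2(5H)-one
Conditions: 30% H2O2, KF, KHCO3, THF/MeOH, 0 °C → rt
Reagents that add atoms: hydrogen peroxide, OO
Why: Tamao oxidation of the alkoxysilane replaces C–Si by C–OH with retention and without allylic transposition; the bicarbonate buffer is mild enough to spare the C3 hydrogen of the butenolide.

Step 13
Reactants: 23 (5S)-5-{[(tert-butyldimethylsilyl)oxy]methyl}-3-(2-{2-[(3E,5S)-3,5-dimethyl-6-phenylhex-3-en-1-yl]-1,3-dioxolan-2-yl}ethyl)-4-(hydroxymethyl)furan-2(5H)-one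
Product: 24 (2Z,4S)-5-[(tert-butyldimethylsilyl)oxy]-2-(2-{2-[(3E,5S)-3,5-dimethyl-6-phenylhex-3-en-1-yl]-1,3-dioxolan-2-yl}ethyl)-3-(hydroxymethyl)pent-2-ene-1,4-diol
Conditions: i-Bu2AlH (5 equiv), CH2Cl2, −78 → 0 °C; aq. potassium sodium tartrate
Reagents that add atoms: none
Why: 1,2-Hydride reduction of the butenolide to the ene-1,4-diol; the alkene geometry set in step 11 is carried over unchanged.

Step 14
Reactants: 24 (2Z,4S)-5-[(tert-butyldimethylsilyl)oxy]-2-(2-{2-[(3E,5S)-3,5-dimethyl-6-phenylhex-3-en-1-yl]-1,3-dioxolan-2-yl}ethyl)-3-(hydroxymethyl)pent-2-ene-1,4-diol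
Product: 25 (1R)-2-[(tert-butyldimethylsilyl)oxy]-1-[(2S,3R)-3-(2-{2-[(3E,5S)-3,5-dimethyl-6-phenylhex-3-en-1-yl]-1,3-dioxolan-2-yl}ethyl)-2,3-bis(hydroxymethyl)oxiran-2-yl]ethan-1-ol
Conditions: Ti(Oi-Pr)4 (1.2 equiv), D-(−)-diethyl tartrate (1.4 equiv), t-BuOOH (2 equiv), 4 Å MS, CH2Cl2, −25 °C; aq. tartaric acid work-up
Reagents that add atoms: tert-butyl hydroperoxide, CC(C)(C)OO
Why: Sharpless asymmetric epoxidation: the two primary allylic hydroxymethyl groups are related by the local twofold axis of the trans-alkene, so both call for the same face with D-(−)-tartrate and should give the oxirane with C4 S and C5 R. The same face is preferred by the substrate when the C3 hydrogen eclipses the alkene (allylic 1,3-strain), and the titanium alkoxide mechanism leaves the remote side-chain alkene alone.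

Step 15
Reactants: 25 (1R)-2-[(tert-butyldimethylsilyl)oxy]-1-[(2S,3R)-3-(2-{2-[(3E,5S)-3,5-dimethyl-6-phenylhex-3-en-1-yl]-1,3-dioxolan-2-yl}ethyl)-2,3-bis(hydroxymethyl)oxiran-2-yl]ethan-1-ol
Product: 26 (1R)-2-[(tert-butyldimethylsilyl)oxy]-1-[(2S,3R)-2,3-bis({[tert-butyldimethylsilyl]oxy}methyl)-3-(2-{2-[(3E,5S)-3,5-dimethyl-6-phenylhex-3-en-1-yl]-1,3-dioxolan-2-yl}ethyl)oxiran-2-yl]ethan-1-ol
Conditions: TBSCl (2.3 equiv), imidazole, CH2Cl2, 0 °C
Reagents that add atoms: tert-butylchlorodimethylsilane, CC(C)(C)[Si](C)(C)Cl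
Why: Silylation of the two primary hydroxyls; the secondary C3 hydroxyl next to the fully substituted oxirane carbon should react far more slowly and stays free.

Step 16
Reactants: 26 (1R)-2-[(tert-butyldimethylsilyl)oxy]-1-[(2S,3R)-2,3-bis({[tert-butyldimethylsilyl]oxy}methyl)-3-(2-{2-[(3E,5S)-3,5-dimethyl-6-phenylhex-3-en-1-yl]-1,3-dioxolan-2-yl}ethyl)oxiran-2-yl]ethan-1-ol
Product: 27 (6E,8S)-1-[(2R,3S)-2,3-bis({[tert-butyldimethylsilyl]oxy}methyl)-3-{(1R)-2-[(tert-butyldimethylsilyl)oxy]-1-hydroxyethyl}oxiran-2-yl]-6,8-dimethyl-9-phenylnon-6-en-3-one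
Conditions: PPTS (0.2 equiv), acetone/H2O (10:1), 40 °C
Reagents that add atoms: water, O
Why: Mild acid-catalysed ketal hydrolysis; the oxirane has an oxygen-bearing carbon on every side and should resist ionisation at this acidity, and primary TBS ethers survive.

Step 17
Reactants: 27 (6E,8S)-1-[(2R,3S)-2,3-bis({[tert-butyldimethylsilyl]oxy}methyl)-3-{(1R)-2-[(tert-butyldimethylsilyl)oxy]-1-hydroxyethyl}oxiran-2-yl]-6,8-dimethyl-9-phenylnon-6-en-3-one
Product: 29 (1S,3R,4S,5S)-3,4,5-tris({[tert-butyldimethylsilyl]oxy}methyl)-1-[(3E,5S)-3,5-dimethyl-6-phenylhex-3-en-1-yl]-2,8-dioxabicyclo[3.2.1]octan-4-ol, via oxocarbenium ion 28 (not isolated)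
Conditions: BF3·OEt2 (0.5 equiv), CH2Cl2, −78 → −20 °C; Et3N quench
Reagents that add atoms: none
Why: BF3 binds the oxirane oxygen and the C1 carbonyl oxygen attacks C5 from the side opposite the breaking C5–O bond, a 5-exo opening that forms C5–O8 with inversion and leaves the oxirane oxygen on C4 as a boron-bound alkoxide in oxocarbenium ion 28. The C3 hydroxyl then adds to C1 of 28, closing the 1,3-dioxane in a 6-endo mode with respect to the C1=O8 bond, and proton transfer frees the C4 hydroxyl and the Lewis acid. The closest known reaction type is the Lewis-acid rearrangement of epoxy ketones to bridged bicyclic ketals, in which a carbonyl oxygen opens the oxirane and an oxygen nucleophile traps the oxocarbenium ion; the fully substituted oxirane and the use of a hydroxyl outside the oxirane are extensions of it. C5 is set by stereospecific inversion of the (R)-oxirane carbon, C4 keeps its oxygen and configuration, and C1 is set by the bridge, since O2 and O8 can span C3 and C5 from one face only. Attack at C5 and not C4 is secured by the exo geometry of the three-atom tether and by the better cation-stabilising ability of C5 (alkyl arm) compared with C4 (next to the electron-poor C3 carbinol, and reachable only by a six-membered endo opening). Capture of 28 by the C4 alkoxide would give a strained 2,7-dioxabicyclo[2.2.1]heptane ketal, but this closure is reversible under the Lewis acid, so warming to −20 °C should drain it into the less strained 2,8-dioxabicyclo[3.2.1]octane. Participation by the carbonyl group pre-empts a free C5 cation and with it the competing 1,2-shift.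

Step 18
Reactants: 29 (1S,3R,4S,5S)-3,4,5-tris({[tert-butyldimethylsilyl]oxy}methyl)-1-[(3E,5S)-3,5-dimethyl-6-phenylhex-3-en-1-yl]-2,8-dioxabicyclo[3.2.1]octan-4-ol
Product: 30 (1S,3R,4S,5S)-1-[(3E,5S)-3,5-dimethyl-6-phenylhex-3-en-1-yl]-3,4,5-tris(hydroxymethyl)-2,8-dioxabicyclo[3.2.1]octan-4-ol
Conditions: HF·pyridine, pyridine, THF, 0 °C → rt
Reagents that add atoms: none
Why: Fluoride cleavage of the three primary silyl ethers under buffered conditions that the bicyclic ketal and the alkene tolerate.

Step 19
Reactants: 30 (1S,3R,4S,5S)-1-[(3E,5S)-3,5-dimethyl-6-phenylhex-3-en-1-yl]-3,4,5-tris(hydroxymethyl)-2,8-dioxabicyclo[3.2.1]octan-4-ol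
Product: 31 (1S,3S,4S,5R)-1-[(3E,5S)-3,5-dimethyl-6-phenylhex-3-en-1-yl]-4-hydroxy-2,8-dioxabicyclo[3.2.1]octane-3,4,5-tricarbaldehyde
Conditions: Dess–Martin periodinane (6 equiv), NaHCO3, CH2Cl2, 0 °C → rt
Reagents that add atoms: none
Why: Hypervalent-iodine oxidation of the three primary alcohols; the tertiary C4 hydroxyl cannot be oxidised, and excess oxidant is used so that all three carbinols are converted before hydroxy aldehydes can settle as lactols.

Step 20
Reactants: 31 (1S,3S,4S,5R)-1-[(3E,5S)-3,5-dimethyl-6-phenylhex-3-en-1-yl]-4-hydroxy-2,8-dioxabicyclo[3.2.1]octane-3,4,5-tricarbaldehyde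
Product: 32 (1S,3S,4S,5R)-1-[(3E,5S)-3,5-dimethyl-6-phenylhex-3-en-1-yl]-4-hydroxy-2,8-dioxabicyclo[3.2.1]octane-3,4,5-tricarboxylic acid
Conditions: NaClO2, NaH2PO4, 2-methylbut-2-ene, t-BuOH/H2O, 0 °C → rt
Reagents that add atoms: sodium chlorite, [Na+].[O-]Cl=O
Why: Pinnick oxidation of the three aldehydes to the acids; the weakly acidic buffer should not epimerise C3, and the alkene scavenger protects the side-chain double bond from hypochlorous acid.

Compound list

1 | methyl (2R)-3-bromo-2-methylpropanoate | COC(=O)[C@@H](C)CBr | starting material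
2 | iodobenzene | Ic1ccccc1 | starting material
3 | [(2R)-3-methoxy-2-methyl-3-oxopropyl]zinc bromide (not isolated) | COC(=O)[C@@H](C)C[Zn]Br | intermediate
4 | methyl (2S)-2-methyl-3-phenylpropanoate | COC(=O)[C@@H](C)Cc1ccccc1 | intermediate
5 | (2S)-2-methyl-3-phenylpropanal | O=C[C@@H](C)Cc1ccccc1 | intermediate
6 | (prop-1-en-2-yl)magnesium bromide | CC(=C)[Mg]Br | starting material
7 | (3RS,4S)-2,4-dimethyl-5-phenylpent-1-en-3-ol (both C3 epimers) | C=C(C)C(O)[C@@H](C)Cc1ccccc1 | intermediate
8 | triethyl orthoacetate (1,1,1-triethoxyethane) | CCOC(C)(OCC)OCC | starting material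
9 | (4S)-3-[(1-ethoxyethenyl)oxy]-2,4-dimethyl-5-phenylpent-1-ene (ketene acetal, not isolated) | C=C(OCC)OC(C(C)=C)[C@@H](C)Cc1ccccc1 | intermediate
10 | ethyl (4E,6S)-4,6-dimethyl-7-phenylhept-4-enoate | C/C(=C\[C@@H](C)Cc1ccccc1)CCC(=O)OCC | intermediate
11 | (4E,6S)-N-methoxy-N,4,6-trimethyl-7-phenylhept-4-enamide | C/C(=C\[C@@H](C)Cc1ccccc1)CCC(=O)N(C)OC | intermediate
12 | (4-bromobut-1-yn-1-yl)trimethylsilane | C[Si](C)(C)C#CCCBr | starting material
13 | [4-(trimethylsilyl)but-3-yn-1-yl]magnesium bromide (not isolated) | C[Si](C)(C)C#CCC[Mg]Br | intermediate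
14 | (8E,10S)-8,10-dimethyl-11-phenyl-1-(trimethylsilyl)undec-8-en-1-yn-5-one | C/C(=C\[C@@H](C)Cc1ccccc1)CCC(=O)CCC#C[Si](C)(C)C | intermediate
15 | trimethyl(4-{2-[(3E,5S)-3,5-dimethyl-6-phenylhex-3-en-1-yl]-1,3-dioxolan-2-yl}but-1-yn-1-yl)silane | C/C(=C\[C@@H](C)Cc1ccccc1)CCC1(OCCO1)CCC#C[Si](C)(C)C | intermediate
16 | 2-(but-3-yn-1-yl)-2-[(3E,5S)-3,5-dimethyl-6-phenylhex-3-en-1-yl]-1,3-dioxolane | C/C(=C\[C@@H](C)Cc1ccccc1)CCC1(OCCO1)CCC#C | intermediate
17 | 2-[(tert-butyldimethylsilyl)oxy]-N-methoxy-N-methylacetamide | CON(C)C(=O)CO[Si](C)(C)C(C)(C)C | starting material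
18 | lithium acetylide of 16, (4-{2-[(3E,5S)-3,5-dimethyl-6-phenylhex-3-en-1-yl]-1,3-dioxolan-2-yl}but-1-yn-1-yl)lithium (not isolated) | C/C(=C\[C@@H](C)Cc1ccccc1)CCC1(OCCO1)CCC#C[Li] | intermediate
19 | 1-[(tert-butyldimethylsilyl)oxy]-6-{2-[(3E,5S)-3,5-dimethyl-6-phenylhex-3-en-1-yl]-1,3-dioxolan-2-yl}hex-3-yn-2-one | C/C(=C\[C@@H](C)Cc1ccccc1)CCC1(OCCO1)CCC#CC(=O)CO[Si](C)(C)C(C)(C)C | intermediate
20 | (2S)-1-[(tert-butyldimethylsilyl)oxy]-6-{2-[(3E,5S)-3,5-dimethyl-6-phenylhex-3-en-1-yl]-1,3-dioxolan-2-yl}hex-3-yn-2-ol | C/C(=C\[C@@H](C)Cc1ccccc1)CCC1(OCCO1)CCC#C[C@H](O)CO[Si](C)(C)C(C)(C)C | intermediate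
21 | cyclic vinylmagnesium alkoxide (2,5-dihydro-1,2-oxamagnesole; Mg bonded to the C3 oxygen and to C5; C4 carries the silylmethyl group; not isolated) | C/C(=C\[C@@H](C)Cc1ccccc1)CCC1(OCCO1)CCC2=C(C[Si](C)(C)OC(C)C)[C@@H](CO[Si](C)(C)C(C)(C)C)O[Mg]2 | intermediate
22 | (5S)-5-{[(tert-butyldimethylsilyl)oxy]methyl}-3-(2-{2-[(3E,5S)-3,5-dimethyl-6-phenylhex-3-en-1-yl]-1,3-dioxolan-2-yl}ethyl)-4-{[dimethyl(propan-2-yloxy)silyl]methyl}furan-2(5H)-one | C/C(=C\[C@@H](C)Cc1ccccc1)CCC1(OCCO1)CCC2=C(C[Si](C)(C)OC(C)C)[C@@H](CO[Si](C)(C)C(C)(C)C)OC2=O | intermediate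
23 | (5S)-5-{[(tert-butyldimethylsilyl)oxy]methyl}-3-(2-{2-[(3E,5S)-3,5-dimethyl-6-phenylhex-3-en-1-yl]-1,3-dioxolan-2-yl}ethyl)-4-(hydroxymethyl)furan-2(5H)-one | C/C(=C\[C@@H](C)Cc1ccccc1)CCC1(OCCO1)CCC2=C(CO)[C@@H](CO[Si](C)(C)C(C)(C)C)OC2=O | intermediate
24 | (2Z,4S)-5-[(tert-butyldimethylsilyl)oxy]-2-(2-{2-[(3E,5S)-3,5-dimethyl-6-phenylhex-3-en-1-yl]-1,3-dioxolan-2-yl}ethyl)-3-(hydroxymethyl)pent-2-ene-1,4-diol | C/C(=C\[C@@H](C)Cc1ccccc1)CCC1(OCCO1)CC/C(CO)=C(CO)/[C@H](O)CO[Si](C)(C)C(C)(C)C | intermediate
25 | (1R)-2-[(tert-butyldimethylsilyl)oxy]-1-[(2S,3R)-3-(2-{2-[(3E,5S)-3,5-dimethyl-6-phenylhex-3-en-1-yl]-1,3-dioxolan-2-yl}ethyl)-2,3-bis(hydroxymethyl)oxiran-2-yl]ethan-1-ol | C/C(=C\[C@@H](C)Cc1ccccc1)CCC1(OCCO1)CC[C@]2(CO)O[C@@]2(CO)[C@H](O)CO[Si](C)(C)C(C)(C)C | intermediate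
26 | (1R)-2-[(tert-butyldimethylsilyl)oxy]-1-[(2S,3R)-2,3-bis({[tert-butyldimethylsilyl]oxy}methyl)-3-(2-{2-[(3E,5S)-3,5-dimethyl-6-phenylhex-3-en-1-yl]-1,3-dioxolan-2-yl}ethyl)oxiran-2-yl]ethan-1-ol | C/C(=C\[C@@H](C)Cc1ccccc1)CCC1(OCCO1)CC[C@]2(CO[Si](C)(C)C(C)(C)C)O[C@@]2(CO[Si](C)(C)C(C)(C)C)[C@H](O)CO[Si](C)(C)C(C)(C)C | intermediate
27 | (6E,8S)-1-[(2R,3S)-2,3-bis({[tert-butyldimethylsilyl]oxy}methyl)-3-{(1R)-2-[(tert-butyldimethylsilyl)oxy]-1-hydroxyethyl}oxiran-2-yl]-6,8-dimethyl-9-phenylnon-6-en-3-one (key-step precursor) | C/C(=C\[C@@H](C)Cc1ccccc1)CCC(=O)CC[C@]2(CO[Si](C)(C)C(C)(C)C)O[C@@]2(CO[Si](C)(C)C(C)(C)C)[C@H](O)CO[Si](C)(C)C(C)(C)C | intermediate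
28 | cyclic oxocarbenium ion (4,5-dihydrofuran-1-ium with C1=O8 and the new C5–O8 bond; C4 oxygen bound to BF3; zwitterion, not isolated) | C/C(=C\[C@@H](C)Cc1ccccc1)CCC1=[O+][C@](CO[Si](C)(C)C(C)(C)C)(CC1)[C@](O[B-](F)(F)F)(CO[Si](C)(C)C(C)(C)C)[C@H](O)CO[Si](C)(C)C(C)(C)C | intermediate
29 | (1S,3R,4S,5S)-3,4,5-tris({[tert-butyldimethylsilyl]oxy}methyl)-1-[(3E,5S)-3,5-dimethyl-6-phenylhex-3-en-1-yl]-2,8-dioxabicyclo[3.2.1]octan-4-ol (key-step product) | C/C(=C\[C@@H](C)Cc1ccccc1)CC[C@@]12CC[C@@](CO[Si](C)(C)C(C)(C)C)(O1)[C@](O)(CO[Si](C)(C)C(C)(C)C)[C@@H](CO[Si](C)(C)C(C)(C)C)O2 | intermediate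
30 | (1S,3R,4S,5S)-1-[(3E,5S)-3,5-dimethyl-6-phenylhex-3-en-1-yl]-3,4,5-tris(hydroxymethyl)-2,8-dioxabicyclo[3.2.1]octan-4-ol | C/C(=C\[C@@H](C)Cc1ccccc1)CC[C@@]12CC[C@@](CO)(O1)[C@](O)(CO)[C@@H](CO)O2 | intermediate
31 | (1S,3S,4S,5R)-1-[(3E,5S)-3,5-dimethyl-6-phenylhex-3-en-1-yl]-4-hydroxy-2,8-dioxabicyclo[3.2.1]octane-3,4,5-tricarbaldehyde | C/C(=C\[C@@H](C)Cc1ccccc1)CC[C@@]12CC[C@@](C=O)(O1)[C@](O)(C=O)[C@@H](C=O)O2 | intermediate
32 | (1S,3S,4S,5R)-1-[(3E,5S)-3,5-dimethyl-6-phenylhex-3-en-1-yl]-4-hydroxy-2,8-dioxabicyclo[3.2.1]octane-3,4,5-tricarboxylic acid | C/C(=C\[C@@H](C)Cc1ccccc1)CC[C@@]12CC[C@@](C(=O)O)(O1)[C@](O)(C(=O)O)[C@@H](C(=O)O)O2 | target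

Total step count: 20. Longest linear sequence: 20 steps (1 to 32); 2, 6, 8, 12 and 17 are purchased and enter directly.

Least certain steps

Step 17 (key step). The activated oxirane may rearrange by a 1,2-shift or be opened by fluoride before the carbonyl oxygen engages. Capture of the oxocarbenium ion by the C4 alkoxide may fail to equilibrate at low temperature, or a silyl ether may be lost to the Lewis acid. The fallback interrupts the cascade with an external alcohol and sets out from 27. BF3·OEt2 in CH2Cl2 containing methanol (5 equiv) at −78 °C should open the oxirane through the methyl hemiketal, by the same invertive 5-exo attack at C5, and store C1 as the mixed methyl ketal F1. In a second operation PPTS in warm benzene should exchange the methoxy group for the C3 hydroxyl under thermodynamic control, and the route is rejoined at 29.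

Step 11. The silylmethyl Grignard reagent is less reactive than the vinyl and aryl reagents for which this anti-carbomagnesiation is best established. Addition may be slow, the silyl group may migrate from the primary oxygen to the neighbouring magnesium alkoxide, and carboxylation of the hindered vinylmagnesium may be incomplete. The C3 hydrogen of the butenolide may also epimerise during the oxidation that follows. The fallback builds the butenolide by ring synthesis with C3 from the chiral pool; it sets out from 15 and rejoins at 23.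
- Hydroboration of the silylalkyne with Cy2BH and alkaline H2O2 oxidation should give carboxylic acid F2.
- Esterification (DCC, DMAP) with methyl (2R)-3-[(tert-butyldimethylsilyl)oxy]-2-hydroxypropanoate should give diester F3.
- Dieckmann cyclisation with LiN(SiMe3)2 at −78 °C should give tetronic acid F4.
- Tf2O and i-Pr2NEt should give enol triflate F5.
- Stille coupling with (tributylstannyl)methanol (Pd(PPh3)4, LiCl) should then give 23.

Step 14. The triol may chelate titanium through its 1,3- and cis-1,4-diol motifs and switch off the tartrate-controlled pathway, leaving a slow reaction with poor facial control. Oxygen may also be delivered through the secondary C3 alkoxide, which the same tartrate directs to the opposite face. The fallback changes from reagent control to substrate control and sets out from 24. TBSCl and imidazole should give the tris-silyl allylic alcohol F6, in which only the C3 hydroxyl is free. Hydroxyl-directed epoxidation through that alkoxide (VO(acac)2 or Ti(Oi-Pr)4 without tartrate, t-BuOOH) relies on allylic 1,3-strain for the same face and rejoins the route at 26.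

Step 16. The acid may open the oxirane with water, or the freed carbonyl may start the cascade in the aqueous medium; primary silyl ethers may also be lost. The fallback unmasks the ketone before the oxirane exists and sets out from 24. Silylation gives F6 as above, and PPTS in wet acetone at the alkene stage should give keto alcohol F7. The directed epoxidation described for step 14 then rejoins the route at 27.

Step 19. A first-formed aldehyde may be trapped by a neighbouring hydroxymethyl group as a lactol and oxidised on to a lactone. The trialdehyde may epimerise at C3 or cleave by a retro-aldol path. The fallback sets out from 30. All three hydroxyls are activated before any carbonyl exists (DMSO and (COCl)2, then i-Pr2NEt at −78 °C), and the crude aldehyde is oxidised with NaClO2. The crude acid is esterified with N,N'-diisopropyl-O-tert-butylisourea to the chromatographable tri-tert-butyl ester F8, and CF3CO2H in CH2Cl2 then rejoins the route at 32.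

Further compounds

F1 | step 17 | (2S,3R)-1,4-bis[(tert-butyldimethylsilyl)oxy]-2-[(2S)-2-({[tert-butyldimethylsilyl]oxy}methyl)-5-[(3E,5S)-3,5-dimethyl-6-phenylhex-3-en-1-yl]-5-methoxyoxolan-2-yl]butane-2,3-diol (mixed methyl ketal, both C1 epimers) | C/C(=C\[C@@H](C)Cc1ccccc1)CCC1(OC)CC[C@@](CO[Si](C)(C)C(C)(C)C)(O1)[C@](O)(CO[Si](C)(C)C(C)(C)C)[C@H](O)CO[Si](C)(C)C(C)(C)C
F2 | step 11 | 4-{2-[(3E,5S)-3,5-dimethyl-6-phenylhex-3-en-1-yl]-1,3-dioxolan-2-yl}butanoic acid | C/C(=C\[C@@H](C)Cc1ccccc1)CCC1(OCCO1)CCCC(=O)O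
F3 | step 11 | methyl (2R)-3-[(tert-butyldimethylsilyl)oxy]-2-[(4-{2-[(3E,5S)-3,5-dimethyl-6-phenylhex-3-en-1-yl]-1,3-dioxolan-2-yl}butanoyl)oxy]propanoate | C/C(=C\[C@@H](C)Cc1ccccc1)CCC1(OCCO1)CCCC(=O)O[C@H](CO[Si](C)(C)C(C)(C)C)C(=O)OC
F4 | step 11 | (5R)-5-({[tert-butyldimethylsilyl]oxy}methyl)-3-(2-{2-[(3E,5S)-3,5-dimethyl-6-phenylhex-3-en-1-yl]-1,3-dioxolan-2-yl}ethyl)-4-hydroxyfuran-2(5H)-one | C/C(=C\[C@@H](C)Cc1ccccc1)CCC1(OCCO1)CCC2=C(O)[C@@H](CO[Si](C)(C)C(C)(C)C)OC2=O
F5 | step 11 | (2R)-2-({[tert-butyldimethylsilyl]oxy}methyl)-4-(2-{2-[(3E,5S)-3,5-dimethyl-6-phenylhex-3-en-1-yl]-1,3-dioxolan-2-yl}ethyl)-5-oxo-2,5-dihydrofuran-3-yl trifluoromethanesulfonate | C/C(=C\[C@@H](C)Cc1ccccc1)CCC1(OCCO1)CCC2=C(OS(=O)(=O)C(F)(F)F)[C@@H](CO[Si](C)(C)C(C)(C)C)OC2=O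
F6 | step 14 | (2S,3Z)-1,5-bis[(tert-butyldimethylsilyl)oxy]-3-({[tert-butyldimethylsilyl]oxy}methyl)-4-(2-{2-[(3E,5S)-3,5-dimethyl-6-phenylhex-3-en-1-yl]-1,3-dioxolan-2-yl}ethyl)pent-3-en-2-ol | C/C(=C\[C@@H](C)Cc1ccccc1)CCC1(OCCO1)CC/C(CO[Si](C)(C)C(C)(C)C)=C(CO[Si](C)(C)C(C)(C)C)/[C@H](O)CO[Si](C)(C)C(C)(C)C
F7 | step 16 | (2S,3Z,10E,12S)-1-[(tert-butyldimethylsilyl)oxy]-3,4-bis({[tert-butyldimethylsilyl]oxy}methyl)-2-hydroxy-10,12-dimethyl-13-phenyltrideca-3,10-dien-7-one | C/C(=C\[C@@H](C)Cc1ccccc1)CCC(=O)CC/C(CO[Si](C)(C)C(C)(C)C)=C(CO[Si](C)(C)C(C)(C)C)/[C@H](O)CO[Si](C)(C)C(C)(C)C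
F8 | step 19 | tri-tert-butyl (1S,3S,4S,5R)-1-[(3E,5S)-3,5-dimethyl-6-phenylhex-3-en-1-yl]-4-hydroxy-2,8-dioxabicyclo[3.2.1]octane-3,4,5-tricarboxylate | C/C(=C\[C@@H](C)Cc1ccccc1)CC[C@@]12CC[C@@](C(=O)OC(C)(C)C)(O1)[C@](O)(C(=O)OC(C)(C)C)[C@@H](C(=O)OC(C)(C)C)O2
A1 | alternative 1 | trimethyl 2-[(3E,5S)-3,5-dimethyl-6-phenylhex-3-en-1-yl]-2,4-diethenyl-5-hydroxy-1,3-dioxane-4,5,6-tricarboxylate (vinyl groups at core C1 and C5 cis) | C/C(=C\[C@@H](C)Cc1ccccc1)CC[C@@]1(C=C)O[C@@](C=C)(C(=O)OC)[C@](O)(C(=O)OC)[C@@H](C(=O)OC)O1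
A2 | alternative 1 | trimethyl 1-[(3E,5S)-3,5-dimethyl-6-phenylhex-3-en-1-yl]-4-hydroxy-2,8-dioxabicyclo[3.2.1]oct-6-ene-3,4,5-tricarboxylate | C/C(=C\[C@@H](C)Cc1ccccc1)CC[C@@]12C=C[C@@](C(=O)OC)(O1)[C@](O)(C(=O)OC)[C@@H](C(=O)OC)O2
A3 | alternative 2 | methyl 5-[(3E,5S)-3,5-dimethyl-6-phenylhex-3-en-1-yl]-5-(2-methoxy-2-oxoethoxy)-2-(2-methoxy-2-oxoacetyl)oxolane-2-carboxylate (glycolate oxygen cis to the keto ester arm) | C/C(=C\[C@@H](C)Cc1ccccc1)CC[C@@]1(OCC(=O)OC)CC[C@@](C(=O)OC)(O1)C(=O)C(=O)OC
A4 | alternative 2 | trimethyl (1S,3S,4S,5R)-1-[(3E,5S)-3,5-dimethyl-6-phenylhex-3-en-1-yl]-4-hydroxy-2,8-dioxabicyclo[3.2.1]octane-3,4,5-tricarboxylate | C/C(=C\[C@@H](C)Cc1ccccc1)CC[C@@]12CC[C@@](C(=O)OC)(O1)[C@](O)(C(=O)OC)[C@@H](C(=O)OC)O2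
A5 | alternative 3 | tri-tert-butyl 1-diazo-3-{[(4E,6S)-4,6-dimethyl-7-phenylhept-4-enoyl]oxy}-2-[(trimethylsilyl)oxy]propane-1,2,3-tricarboxylate (core C3 and C4 configured as in the target) | C/C(=C\[C@@H](C)Cc1ccccc1)CCC(=O)O[C@H](C(=O)OC(C)(C)C)[C@@](O[Si](C)(C)C)(C(=O)OC(C)(C)C)C(=[N+]=[N-])C(=O)OC(C)(C)C
A6 | alternative 3 | (E)-1,2-bis(phenylsulfonyl)ethene | O=S(=O)(/C=C/S(=O)(=O)c1ccccc1)c1ccccc1
A7 | alternative 3 | tri-tert-butyl 1-[(3E,5S)-3,5-dimethyl-6-phenylhex-3-en-1-yl]-6,7-bis(phenylsulfonyl)-4-[(trimethylsilyl)oxy]-2,8-dioxabicyclo[3.2.1]octane-3,4,5-tricarboxylate (one trans isomer) | C/C(=C\[C@@H](C)Cc1ccccc1)CC[C@@]12[C@H](S(=O)(=O)c3ccccc3)[C@@H](S(=O)(=O)c3ccccc3)[C@@](C(=O)OC(C)(C)C)(O1)[C@](O[Si](C)(C)C)(C(=O)OC(C)(C)C)[C@@H](C(=O)OC(C)(C)C)O2
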